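Amounts first: oak was charged with less E than D, and its J flattened out at about 25.6% of the D charged, far below what its E could pay for at one E per J.

| setting | oak | summer | spring | noon | winter |
|---|---|---|---|---|---|
| D | 0.37 M | 0.37 M | 0.37 M | 0.37 M | 0.37 M |
| E | 0.19 M | 0.389 M | 0.389 M | 0.389 M | 0.389 M |
| temperature | 50 °C | 50 °C | 75 °C | 25 °C | 100 °C |
| remark | run made earlier |  |  |  |  |
| time |  | 30 min | 30 min | 30 min | 30 min |

oak run (percent of the D charged): time / min: J / % = 1.33: 15.4; 2.50: 20.4; 4.00: 23.2; 5.00: 24.1; 6.00: 25.6

(each reading ± 0.5 percentage points)

- the earlier runs were read with a standard deviation of 0.5 percentage points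
- a reading or a percentage of J counts all its forms, free or not
- the earlier runs do not show what temperature does; that part of a forecast is a guess

* the flask that comes out highest in amount of J, in percent of the D charged, or "all alike" when all lie within 1.5 percentage points (summer / spring / noon / winter / all alike)
* J at the end, in percent of the D charged, summer
* J at the end, in percent of the D charged, spring
* J at the end, in percent of the D charged, noon
* J at the end, in percent of the D charged, winter

We count turnovers, as our own reading of these runs, which they cannot prove. Each D turned costs one E and gives J; each J turned further costs a second E and gives a product we do not see. All amounts below are fractions of the D charged: x is D turned, y is J standing, z is J turned further, a is D left and ρ is E charged. When E is spent, x + z = ρ and y = x − z. For oak we take the last reading, at 6.00 min, as that end: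

ρ = 51.4%, x = (y + ρ)/2 = 38.5%, z = x − y = 12.9%, a = 61.5%

We take both steps as first order in [E], so [E] cancels between them, as between two substrates competing for one enzyme. Per D turned, J is lost at s·[J]/[D]. We take [J]/[D] to climb roughly straight from nothing, so its mean is 0.5 of its end value, which gives z = s·x·(y/a)/2:

s = 2·z·a/(y·x) = 1.61

This s, the constant of J's loss to E over the constant of D's use of E (a selectivity factor), is a reading with the scatter of oak in it, and it is what we carry.

Summer has the same temperature and a longer time than oak, 30 min against the 6.00 min of oak's last reading, so we assume that E is spent there too. Then y = 2x − ρ and z = ρ − x, and the same formula becomes a quadratic in x: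

ρ = 105%, x = 65.5%, y = 25.9%

So by our count summer, with 0.389 M of E, stands at 25.9% of J, where oak, with 0.19 M of E, was read at 25.6%. For the other flasks we have no s, since the earlier runs do not show what temperature does.

The forecast read oak differently, “each J seems to use two E”, and gave 52.4% for summer, 52.2% for spring, 47.5% for noon and 51% for winter, with summer highest. Our summer figure lies 26 percentage points below its figure.

The flasks end at 25.7% in summer, 19.3% in spring, 35.0% in noon and 14.5% in winter, so noon stands highest.

    Q ⇌ J, rate k1*(cs1 - [J]) while solid is left; crystals form when [J] > cs1 (solubility = 0.230 M, k = 12.0 /min)
    L → J (k = 3.10 /min, Ea = 73.0 kJ/mol)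
    E + J → Z (k = 0.270 /M/min, Ea = 64.0 kJ/mol)
    D + E → L + X (k = 0.240 /M/min, Ea = 50.0 kJ/mol)
    (constants at 25 °C)

The loss of E + J to Z has an activation energy 14.0 kJ/mol above that of D + E, and their constants are alike at 18.9 °C. The end states of D, J and Z, put through our formula, read s lower for noon than for summer and lower for summer than for winter: 0.925 for noon, 1.64 for summer and 4.20 for winter.

Readings and results were computed on assumed constants; scatter was added.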